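**Remark on the chemistry (assumptions).** The SMILES is read as the (3R)-isoflavanone; CIP order at C3 is C4 > C2 > C1' > H. The two phenols are carried as tert-butyldimethylsilyl (TBS) ethers. L* = 2,6-bis[trans-4-(methoxymethyl)-5-phenyl-4,5-dihydrooxazol-2-yl]pyridine. Its sense of induction on a ring-embedded bromo ketone is not known in advance; the first analysis shows which antipode leads to the (R)-ketone.

## The problem

Target 17 is a 3-arylchroman-4-one. Ring A is a phloroglucinol-type benzene with free OH at C5 and C7, ring C is the pyranone with a plain methylene at C2, and ring B sits on C3 with a 2'-methoxy group and an angularly fused 2,2-dimethyl-2H-pyran (ring D). The only stereocenter, C3, is benzylic and α to the C4 carbonyl. It enolizes under base or acid and no second stereocenter can relay or restore it, so it must be set by a reagent, late, and then kept away from base. The C3–C1' bond joins this labile center to an electron-rich arene with an ortho-methoxy group. Ring C is a β-aryloxy ketone that opens by retro-oxa-Michael reaction under strong base. Ring D holds a styrene-type alkene that rules out hydrogenolysis, electrophilic halogen or oxidants and strong acid once it is present, and its angular fusion is not what electrophilic substitution or Claisen chemistry of a resorcinol ether gives by default. The feature that opens the key step is that C3 is a secondary carbon bonded directly to the C4 carbonyl, with a stereochemically silent C2 beside it. A C3–Br bond there is cleaved by one-electron reduction to a planar, carbonyl-conjugated C3 radical, so both enantiomers of a racemic 3-bromochroman-4-one pass through the same intermediate. The C3–C1' bond and the configuration can therefore be set in one catalyst-controlled event.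

## Retrosynthesis

**17 ⇒ 16.** Only the two O–Si bonds are cut. TBS is chosen because buffered fluoride removes it without base (C3), without hydrogen (ring D) and without strong acid, and because it tolerates organozinc and nickel chemistry.

**16 ⇒ 6 + 15 (key cut, C3–C1').** Cutting C3–C4 or C2–O1 instead would give open-chain precursors in which C3 still has to be set separately. The C3–C1' cut splits the molecule into a racemic bromo ketone 6 (rings A/C) and an arylzinc 15 (rings B/D), and the stereocenter arises in the bond-forming step. The forward reaction must be enantioconvergent, must tolerate the ortho-methoxy group, must not eliminate toward the chromone, and must not enolize its own product.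

**6 ⇒ 4 ⇒ 1 + 2.** The C3–Br bond comes from the enol silane 5 of the ketone, so that bromine goes to C3 and not to ring A. Ring C is cut at C4–C4a (Friedel–Crafts) and O1–C2 (etherification). The threefold symmetry of phloroglucinol 1 removes every regiochemical question.

**15 ⇒ 13 ⇒ 11 ⇒ 8 + 9 ⇒ 7.** The C–Zn bond comes from C–Br. Ring D is cut at its O–C(CH3)2 bond and at the aryl–C4 bond. The aryl–C bond is made by lithiation of 8 at the one hydrogen flanked by OMe and OMOM, so the angular fusion is fixed by acidity. A propargyl ether Claisen route would favour the linear isomer, and bromination of a preformed chromene would give C6/C8 mixtures and attack the alkene. The bromine is already in place in commercial phenol 7.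

## Roads not taken

**Alternative 1:** (the obvious route) C2 is excised from ring C and the C4–C4a bond is cut. Forward: acylation of 1 with arylacetic acid A1 gives deoxybenzoin A2, one-carbon cyclization gives isoflavone A3, and the C2=C3 bond is reduced. The chosen plan is better for three reasons:
- The strongly acidic acylation is not survivable for ring D, so ring D would have to be built late, where the angular/linear question returns.
- C3 passes through a planar state and has to be recovered by an asymmetric reduction to the 4-ol plus re-oxidation.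
- The sequence is linear and longer, and A1 itself needs a homologation.

**Alternative 2:** The C3–H bond is cut. Forward key step: decarboxylative asymmetric protonation of racemic allyl β-keto ester A6 with a zerovalent palladium/chiral phosphinooxazoline catalyst and a proton donor. A6 would come from β-keto ester A4 (from 4) and aryllead triacetate A5 (tetravalent lead, from 13). The chosen plan is better because this route makes the C3–C1' bond and the stereocenter in two separate operations, adds three steps and stoichiometric lead, and must build a quaternary carbon next to an ortho-methoxy arene before removing it again.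

**Alternative 3:** The C3–C1' bond is made by migration. Forward: neoflavene A7 (from 4 and 13) is dihydroxylated asymmetrically to cis-diol A8 and converted to monomesylate A9; Et3Al then promotes a semipinacol shift of ring B from C4 to C3 with inversion, giving 16. The shift is stereospecific and non-basic, which is attractive. The chosen plan is better because:
- The osmium reagent would have to prefer the hindered C3=C4 alkene of A7 over the ring D alkene.
- Three more steps are needed.
- Ring contraction by C4a migration competes whenever the mesylate of A9 is equatorial.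
- The doubly benzylic carbinol ionizes easily.

Key step: step 6

## Route

Step 1
Reactants: 1 phloroglucinol; 2 3-chloropropanoic acid
Product: 4 5,7-dihydroxychroman-4-one, via chloroketone 3 (not isolated)
Conditions: CF3SO3H, 80 °C; extractive work-up; 2 M NaOH (aq), 0 °C → rt; HCl to pH 3
Reagents that add atoms: none
Why: Friedel–Crafts acylation of the symmetric triol gives one aryl ketone; base then closes ring C by intramolecular Williamson etherification (6-exo-tet), the two ortho hydroxyls being equivalent.

Step 2
Reactants: 4 5,7-dihydroxychroman-4-one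
Product: 6 rac-3-bromo-5,7-bis(tert-butyldimethylsilyloxy)chroman-4-one, via tris-silyl enol ether 5 (not isolated)
Conditions: TBSOTf (3.3 equiv), Et3N, CH2Cl2, 0 °C → rt; aq. NaHCO3 work-up; NBS (1.0 equiv), THF, −78 → 0 °C
Reagents that add atoms: tert-butyldimethylsilyl trifluoromethanesulfonate, CC(C)(C)[Si](C)(C)OS(=O)(=O)C(F)(F)F; N-bromosuccinimide, O=C1CCC(=O)N1Br
Why: TBSOTf/Et3N silylates both phenols and soft-enolizes the ketone toward C3, its only enolizable position, without a free enolate that could open ring C. NBS then brominates the enol ether carbon (α-bromination via silyl enol ether), which is far more nucleophilic than the silyloxy-flanked C6 and C8; the product is racemic by design.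

Step 3
Reactants: 7 4-bromo-3-methoxyphenol
Product: 8 1-bromo-2-methoxy-4-(methoxymethoxy)benzene
Conditions: MOMCl, i-Pr2NEt, CH2Cl2, 0 °C → rt
Reagents that add atoms: chloromethyl methyl ether, COCCl
Why: Standard phenol MOM protection; the MOM ether is the second ortho-directing group for step 4 and leaves under the acid that closes ring D in step 5.

Step 4
Reactants: 8 1-bromo-2-methoxy-4-(methoxymethoxy)benzene; 9 3-methylbut-2-enal
Product: 11 rac-1-[3-bromo-2-methoxy-6-(methoxymethoxy)phenyl]-3-methylbut-2-en-1-ol, via aryllithium 10 (not isolated)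
Conditions: lithium 2,2,6,6-tetramethylpiperidide (LiTMP), THF, −78 °C; 9, −78 °C; H2O
Reagents that add atoms: none
Why: Directed ortho-metalation removes the hydrogen flanked by OMe and OMOM, the most acidic one, and an amide base avoids bromine–lithium exchange; 1,2-addition of 10 to the enal follows. The new carbinol center is racemic and is destroyed in step 5.

Step 5
Reactants: 11 rac-1-[3-bromo-2-methoxy-6-(methoxymethoxy)phenyl]-3-methylbut-2-en-1-ol
Product: 13 6-bromo-5-methoxy-2,2-dimethyl-2H-chromene, via hydroxyalkyl phenol 12 (not isolated)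
Conditions: p-TsOH·H2O (cat.), MeOH, 50 °C
Reagents that add atoms: none
Why: Acid cleaves the MOM acetal and ionizes the benzylic/allylic alcohol; the phenol oxygen closes on the tertiary allyl terminus (equivalently, oxa-6π electrocyclization of the ortho-quinone methide) to give the 2,2-dimethyl-2H-chromene. Reversible methanolysis of the allyl cation leads to the same product, and the ring fusion is fixed by the lithiation site of step 4.

Step 6
Reactants: 6 rac-3-bromo-5,7-bis(tert-butyldimethylsilyloxy)chroman-4-one; 13 6-bromo-5-methoxy-2,2-dimethyl-2H-chromene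
Product: 16 (R)-5,7-bis(tert-butyldimethylsilyloxy)-3-(5-methoxy-2,2-dimethyl-2H-chromen-6-yl)chroman-4-one, via arylmagnesium bromide 14 (not isolated), via arylzinc iodide 15 (not isolated)
Conditions: 13, Mg, THF, rt; ZnI2, THF, rt; then 6, NiCl2·glyme (5 mol %), L* (6.5 mol %, antipode giving 16), glyme/THF, −30 °C (15 in 1.3–1.5 equiv)
Reagents that add atoms: none
Why: Proposed new method: nickel/pybox-catalysed enantioconvergent Negishi arylation is established for open-chain secondary α-bromo ketones with arylzinc iodides, and its extension to a ring-embedded α-bromo ketone is the untested part. Mechanism: ligated monovalent nickel abstracts bromine from either enantiomer of 6 to give the same planar C3 radical conjugated with the C4 carbonyl; the arylnickel complex formed by transmetalation from 15 captures it, and reductive elimination from trivalent nickel forms the C3–C1' bond. No ring is closed; rings A/C and B/D arrive intact. C3 is set under catalyst control: the C2-symmetric pybox pocket distinguishes the faces of a radical whose substituents (acyl carbon C4 against methylene C2) are the same pair it distinguishes in the open-chain cases, here locked in one geometry by ring C. Required selectivities are face selectivity at C3 (ligand), coupling over β-hydride loss from C2 or β-aryloxide loss of O1 (the tridentate ligand leaves no free cis site, and the ring holds the C2–O1 bond near the nodal plane of the C3 π-system), and survival of the new C3–H (ArZnI is too weakly basic to enolize the ketone at −30 °C and no other base is present). The ortho-methoxy group of 15 is the main steric demand on transmetalation.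

Step 7
Reactants: 16 (R)-5,7-bis(tert-butyldimethylsilyloxy)-3-(5-methoxy-2,2-dimethyl-2H-chromen-6-yl)chroman-4-one
Product: 17 (R)-5,7-dihydroxy-3-(5-methoxy-2,2-dimethyl-2H-chromen-6-yl)chroman-4-one
Conditions: HF·pyridine, pyridine/THF, 0 °C
Reagents that add atoms: none
Why: Fluoride cleaves both aryl silyl ethers in a weakly acidic, buffered medium, so C3 should not be enolized and the ring D alkene should not be protonated.

## Compound list

1 | phloroglucinol (benzene-1,3,5-triol) | Oc1cc(O)cc(O)c1 | starting material
2 | 3-chloropropanoic acid | OC(=O)CCCl | starting material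
3 | 3-chloro-1-(2,4,6-trihydroxyphenyl)propan-1-one | O=C(CCCl)c1c(O)cc(O)cc1O | intermediate (not isolated)
4 | 5,7-dihydroxychroman-4-one | O=C1CCOc2cc(O)cc(O)c12 | intermediate
5 | 4,5,7-tris(tert-butyldimethylsilyloxy)-2H-chromene | CC(C)(C)[Si](C)(C)OC1=CCOc2cc(O[Si](C)(C)C(C)(C)C)cc(O[Si](C)(C)C(C)(C)C)c12 | intermediate (not isolated)
6 | rac-3-bromo-5,7-bis(tert-butyldimethylsilyloxy)chroman-4-one | O=C1C(Br)COc2cc(O[Si](C)(C)C(C)(C)C)cc(O[Si](C)(C)C(C)(C)C)c12 | intermediate
7 | 4-bromo-3-methoxyphenol | COc1cc(O)ccc1Br | starting material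
8 | 1-bromo-2-methoxy-4-(methoxymethoxy)benzene | COCOc1ccc(Br)c(OC)c1 | intermediate
9 | 3-methylbut-2-enal | CC(C)=CC=O | starting material
10 | [3-bromo-2-methoxy-6-(methoxymethoxy)phenyl]lithium | [Li]c1c(OC)c(Br)ccc1OCOC | intermediate (not isolated)
11 | rac-1-[3-bromo-2-methoxy-6-(methoxymethoxy)phenyl]-3-methylbut-2-en-1-ol | CC(C)=CC(O)c1c(OC)c(Br)ccc1OCOC | intermediate
12 | 4-bromo-2-(1-hydroxy-3-methylbut-2-en-1-yl)-3-methoxyphenol | CC(C)=CC(O)c1c(OC)c(Br)ccc1O | intermediate (not isolated)
13 | 6-bromo-5-methoxy-2,2-dimethyl-2H-chromene | COc1c(Br)ccc2OC(C)(C)C=Cc12 | intermediate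
14 | (5-methoxy-2,2-dimethyl-2H-chromen-6-yl)magnesium bromide | COc1c([Mg]Br)ccc2OC(C)(C)C=Cc12 | intermediate (not isolated)
15 | (5-methoxy-2,2-dimethyl-2H-chromen-6-yl)zinc iodide | COc1c([Zn]I)ccc2OC(C)(C)C=Cc12 | intermediate (not isolated)
16 | (R)-5,7-bis(tert-butyldimethylsilyloxy)-3-(5-methoxy-2,2-dimethyl-2H-chromen-6-yl)chroman-4-one | COc1c([C@@H]2COc3cc(O[Si](C)(C)C(C)(C)C)cc(O[Si](C)(C)C(C)(C)C)c3C2=O)ccc2c1C=CC(C)(C)O2 | intermediate
17 | (R)-5,7-dihydroxy-3-(5-methoxy-2,2-dimethyl-2H-chromen-6-yl)chroman-4-one | COc1c([C@@H]2COc3cc(O)cc(O)c3C2=O)ccc2c1C=CC(C)(C)O2 | target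

## Step count and risk

Total: 7 steps. Longest linear sequence: 5 steps (steps 3–7); the ring A/C branch is 4 steps (1, 2, 6, 7).

**Step 6 (key step, proposed new method).** The likely failures are poor face selectivity, because the ligand pocket was shaped on open-chain bromo ketones; loss of HBr or β-hydride elimination toward the chromone; bromine–zinc exchange that only reduces 6; and slow transmetalation of the ortho-methoxy arylzinc. The fallback uses known chemistry, sets out from 4 and 13, and returns at 16:
- 4 is silylated (TBSOTf, 2,6-lutidine, CH2Cl2) to 5,7-bis(tert-butyldimethylsilyloxy)chroman-4-one F1.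
- Pd-catalysed ketone α-arylation of F1 with 13 (Pd(OAc)2, XPhos, K3PO4, toluene, 80 °C) gives racemic 5,7-bis(tert-butyldimethylsilyloxy)-3-(5-methoxy-2,2-dimethyl-2H-chromen-6-yl)chroman-4-one F2.
- Asymmetric transfer hydrogenation with dynamic kinetic resolution (RuCl[(R,R)-TsDPEN](p-cymene), HCO2H/Et3N, EtOAc, 40 °C) should give the cis alcohol (3R,4R)-5,7-bis(tert-butyldimethylsilyloxy)-3-(5-methoxy-2,2-dimethyl-2H-chromen-6-yl)chroman-4-ol F3. Et3N equilibrates the enantiomers of F2 through the enol while the catalyst reduces one of them.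
- Dess–Martin periodinane (NaHCO3, CH2Cl2, 0 °C) restores the C4 ketone without touching C3 and gives 16.

**Step 4.** Competing deprotonation next to bromine, followed by aryne formation or halogen migration, would erode the regiochemistry; incomplete metalation is also possible. The fallback sets out from 9 and returns at 15:
- 9 and commercial 2,4-dihydroxybenzaldehyde F4 (pyridine, 120 °C) give 5-hydroxy-2,2-dimethyl-2H-chromene-6-carbaldehyde F5. The chelated 2-OH is kept out of play, so the 4-OH forms the pyran at the carbon between the oxygens.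
- MeI, K2CO3, acetone gives 5-methoxy-2,2-dimethyl-2H-chromene-6-carbaldehyde F6.
- Pinnick oxidation (NaClO2, NaH2PO4, 2-methylbut-2-ene) gives 5-methoxy-2,2-dimethyl-2H-chromene-6-carboxylic acid F7.
- Ipso-iododecarboxylation (I2, K3PO4, MeCN, 100 °C) gives 6-iodo-5-methoxy-2,2-dimethyl-2H-chromene F8; iodine attack on the ring D alkene is a possible complication here.
- Zinc insertion (Zn dust, LiCl, THF, 50 °C) gives 15.

**Step 2.** Electrophilic bromination of ring A at C6/C8 may compete with the enol ether, and 6 may lose HBr on handling. The fallback sets out from 5 and returns at 6. Rubottom oxidation (mCPBA, NaHCO3, CH2Cl2, 0 °C; then camphorsulfonic acid, MeOH) gives racemic 3-hydroxy-5,7-bis(tert-butyldimethylsilyloxy)chroman-4-one F9. Appel bromination (CBr4, PPh3, CH2Cl2, 0 °C) then introduces bromine as a nucleophile and gives 6.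

**Step 7.** Enolization at C3 during desilylation would erode the enantiomeric purity, and protonation of ring D is a lesser concern. The fallback sets out from 16 and ends at 17, masking the ketone while the silyl groups leave:
- i-Bu2AlH (CH2Cl2, −78 °C) gives (3R)-5,7-bis(tert-butyldimethylsilyloxy)-3-(5-methoxy-2,2-dimethyl-2H-chromen-6-yl)chroman-4-ol F10 as C4 epimers, with C3 no longer enolizable.
- Bu4NF (THF, 0 °C) gives (3R)-3-(5-methoxy-2,2-dimethyl-2H-chromen-6-yl)chromane-4,5,7-triol F11.
- Activated MnO2 (EtOAc, rt) oxidizes the hydroxy-activated benzylic C4 alcohol under neutral conditions to 17.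

## Further compounds

F1 | step 6 | 5,7-bis(tert-butyldimethylsilyloxy)chroman-4-one | O=C1CCOc2cc(O[Si](C)(C)C(C)(C)C)cc(O[Si](C)(C)C(C)(C)C)c12
F2 | step 6 | rac-5,7-bis(tert-butyldimethylsilyloxy)-3-(5-methoxy-2,2-dimethyl-2H-chromen-6-yl)chroman-4-one | COc1c(C2COc3cc(O[Si](C)(C)C(C)(C)C)cc(O[Si](C)(C)C(C)(C)C)c3C2=O)ccc2c1C=CC(C)(C)O2
F3 | step 6 | (3R,4R)-5,7-bis(tert-butyldimethylsilyloxy)-3-(5-methoxy-2,2-dimethyl-2H-chromen-6-yl)chroman-4-ol | COc1c([C@@H]2COc3cc(O[Si](C)(C)C(C)(C)C)cc(O[Si](C)(C)C(C)(C)C)c3[C@@H]2O)ccc2c1C=CC(C)(C)O2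
F4 | step 4 | 2,4-dihydroxybenzaldehyde | O=Cc1ccc(O)cc1O
F5 | step 4 | 5-hydroxy-2,2-dimethyl-2H-chromene-6-carbaldehyde | CC1(C)C=Cc2c(O1)ccc(C=O)c2O
F6 | step 4 | 5-methoxy-2,2-dimethyl-2H-chromene-6-carbaldehyde | COc1c(C=O)ccc2OC(C)(C)C=Cc12
F7 | step 4 | 5-methoxy-2,2-dimethyl-2H-chromene-6-carboxylic acid | COc1c(C(=O)O)ccc2OC(C)(C)C=Cc12
F8 | step 4 | 6-iodo-5-methoxy-2,2-dimethyl-2H-chromene | COc1c(I)ccc2OC(C)(C)C=Cc12
F9 | step 2 | rac-3-hydroxy-5,7-bis(tert-butyldimethylsilyloxy)chroman-4-one | O=C1C(O)COc2cc(O[Si](C)(C)C(C)(C)C)cc(O[Si](C)(C)C(C)(C)C)c12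
F10 | step 7 | (3R)-5,7-bis(tert-butyldimethylsilyloxy)-3-(5-methoxy-2,2-dimethyl-2H-chromen-6-yl)chroman-4-ol, C4 epimers | COc1c([C@@H]2COc3cc(O[Si](C)(C)C(C)(C)C)cc(O[Si](C)(C)C(C)(C)C)c3C2O)ccc2c1C=CC(C)(C)O2
F11 | step 7 | (3R)-3-(5-methoxy-2,2-dimethyl-2H-chromen-6-yl)chromane-4,5,7-triol, C4 epimers | COc1c([C@@H]2COc3cc(O)cc(O)c3C2O)ccc2c1C=CC(C)(C)O2
A1 | alternative 1 | 2-(5-methoxy-2,2-dimethyl-2H-chromen-6-yl)acetic acid | COc1c(CC(=O)O)ccc2OC(C)(C)C=Cc12
A2 | alternative 1 | 2-(5-methoxy-2,2-dimethyl-2H-chromen-6-yl)-1-(2,4,6-trihydroxyphenyl)ethan-1-one | COc1c(CC(=O)c3c(O)cc(O)cc3O)ccc2OC(C)(C)C=Cc12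
A3 | alternative 1 | 5,7-dihydroxy-3-(5-methoxy-2,2-dimethyl-2H-chromen-6-yl)-4H-chromen-4-one | COc1c(C3=COc4cc(O)cc(O)c4C3=O)ccc2OC(C)(C)C=Cc12
A4 | alternative 2 | allyl rac-5,7-bis(tert-butyldimethylsilyloxy)-4-oxochroman-3-carboxylate | C=CCOC(=O)C1COc2cc(O[Si](C)(C)C(C)(C)C)cc(O[Si](C)(C)C(C)(C)C)c2C1=O
A5 | alternative 2 | (5-methoxy-2,2-dimethyl-2H-chromen-6-yl)lead triacetate | COc1c([Pb](OC(C)=O)(OC(C)=O)OC(C)=O)ccc2OC(C)(C)C=Cc12
A6 | alternative 2 | allyl rac-5,7-bis(tert-butyldimethylsilyloxy)-3-(5-methoxy-2,2-dimethyl-2H-chromen-6-yl)-4-oxochroman-3-carboxylate | C=CCOC(=O)C1(COc2cc(O[Si](C)(C)C(C)(C)C)cc(O[Si](C)(C)C(C)(C)C)c2C1=O)c3ccc4OC(C)(C)C=Cc4c3OC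
A7 | alternative 3 | 5,7-bis(tert-butyldimethylsilyloxy)-4-(5-methoxy-2,2-dimethyl-2H-chromen-6-yl)-2H-chromene | COc1c(C2=CCOc3cc(O[Si](C)(C)C(C)(C)C)cc(O[Si](C)(C)C(C)(C)C)c23)ccc4OC(C)(C)C=Cc14
A8 | alternative 3 | (3S,4R)-5,7-bis(tert-butyldimethylsilyloxy)-4-(5-methoxy-2,2-dimethyl-2H-chromen-6-yl)chromane-3,4-diol | O[C@H]1COc2cc(O[Si](C)(C)C(C)(C)C)cc(O[Si](C)(C)C(C)(C)C)c2[C@]1(O)c3ccc4OC(C)(C)C=Cc4c3OC
A9 | alternative 3 | (3S,4R)-5,7-bis(tert-butyldimethylsilyloxy)-4-hydroxy-4-(5-methoxy-2,2-dimethyl-2H-chromen-6-yl)chroman-3-yl methanesulfonate | CS(=O)(=O)O[C@H]1COc2cc(O[Si](C)(C)C(C)(C)C)cc(O[Si](C)(C)C(C)(C)C)c2[C@]1(O)c3ccc4OC(C)(C)C=Cc4c3OC
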